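The overall equation gives an invariant: [Sbt] + [Pdt] stays at the Sbt charged, so the Sbt used, divided by the Ctl charged, gives apparent turnovers, an upper count, since any Sbt that reacts without Ctl enters it too.

| flask | Sbt | Ptn | Ctl | time |
|---|---|---|---|---|
| north-west | 0.120 M | 0.180 M | 2.40 × 10⁻⁴ M |  |
| south-west | 0.0600 M | 0.120 M | 2.40 × 10⁻⁴ M |  |
| south | 0.120 M | 0.0900 M | 2.40 × 10⁻⁴ M |  |
| north-east | 0.120 M | 0.180 M | 4.80 × 10⁻⁴ M |  |
| north | 0.600 M | 0.180 M | 2.40 × 10⁻⁴ M | 150 min |

- north-west run (time / min: [Sbt] / M): 11: 0.0793; 35: 0.0559; 66: 0.0475; 100: 0.0435; 150: 0.0411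
- south-west run (time / min: [Sbt] / M): 11: 0.0434; 35: 0.0307; 66: 0.0250; 100: 0.0224; 150: 0.0187
- south run (time / min: [Sbt] / M): 11: 0.0943; 35: 0.0763; 66: 0.0685; 100: 0.0649; 150: 0.0638
- north-east run (time / min: [Sbt] / M): 11: 0.0595; 35: 0.0353; 66: 0.0264; 100: 0.0235; 150: 0.0213

(scatter of a reading: 4 × 10⁻⁴ M)

1. order of the initial rate in [Ctl], near the charge of the north-west run, the rate being that where two percent of its Sbt are Pdt
2. order of the initial rate in [Ptn], near the charge of the north-west run, the rate being that where two percent of its Sbt are Pdt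
3. the south-west run starts with 0.0600 M less of Sbt and of Ptn than the north-west run, and with no Pdt. Compared where both hold the same amount of Sbt, once fifteen percent of what the south-west run was charged with has turned into Pdt, is the south-west run faster, slower or alike (within a tenth)?
4. Sbt in the north run at 150 min, as a share of the Sbt charged

- Overall: Sbt + Ptn -> Pdt, with Ctl as catalyst.
- Constant volume, constant temperature.
- An order is taken over about fifteen percent of the charge, up and down.

At 150 min the north-west run has used 0.0789 M of Sbt against 0.180 M of Ptn charged, so Sbt is the limiting reagent of the overall equation, yet the run stalls with 0.0411 M of Sbt present. The counts at 150 min are 329 apparent turnovers in the north-west run and 206 in the north-east run.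

My own reckoning is that Ptn also leaves by a path second order in itself, a guess the table tests. Then d[Ptn]/d[Sbt] = 1 + a[Ptn]/[Sbt], where a is a selectivity factor: the Ptn lost by that path per Ptn reaching Pdt at equal [Sbt] and [Ptn].

The stalled share f of Sbt then follows from a and ρ, the Ptn charged over the Sbt charged: f = (1 + (a − 1)ρ)^(−1/(a − 1)). The north-west run has ρ = 1.50 and ln(1/f) = 1.07, taking its last reading as the stall. One Newton step from a − 1 = 0.5 gives the reading a = 1.62.

| Run | ρ | Stall from a | Reading at 150 min |
|---|---|---|---|
| South | 0.750 | 0.0649 M | 0.0638 M |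
| South-west | 2.00 | 0.0164 M | 0.0187 M |
| North-east | 1.50 | 0.0416 M | 0.0213 M |

The south reading lies 0.00110 M below its stall, and the south-west reading lies 0.00230 M above its stall while still falling. The north-east reading is far lower than its stall, so one a serves across the Sbt and Ptn charges at 2.40 × 10⁻⁴ M of Ctl, but it does not carry over to 4.80 × 10⁻⁴ M. The north run has the north-west Ctl charge, so I use a there: f = 76.0%.

The forecast gives 0.9 in Ctl (0.82 to 0.98), 0.68 in Ptn (0.5 to 0.85), faster, and 71% (70% to 75%), on the ground that “excess Sbt nearly exhausts Ptn”. My share is higher than its 71%.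

The simulation gives orders of 0.87 in Ctl and 1.0 in Ptn, faster, and 75.5%; the forecast parts from it on the Ptn order, 0.68 against 1.0.

    2 Ctl ⇌ Ctl2, settled at all times (12300 M⁻¹)
    Ctl2 + Sbt + Ptn → Pdt + Ctl2 (3090 M⁻² min⁻¹)
    Sbt + Ptn → Pdt (0.1044 M⁻¹ min⁻¹)
    2 Ptn → L (0.2562 M⁻¹ min⁻¹)

In the north-west run, Pdt formed at 0.0071 M min⁻¹ near the start while Ptn also paired to L, and Pdt reached half of the Sbt charged by 28.7 min. In the north run, with a at 1.62, [Sbt]/(a[Ptn]) began at 2.05, and at 150 min it held 75.5% of its Sbt, the Pdt made being 81.7% of its Ptn charge.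

The runs were generated by integration with made-up constants; noise was put on by code.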